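## Retrosynthetic overview
1. Ferutinine ⇒ Yamaguchi esterification of jaeschkeanadiol (**17**, 17 heavy atoms) with 4-(TBSO)benzoic acid (**12**, 17 heavy atoms), two halves of equal size joined last.
2. **17** ⇒ ring-closing metathesis between the allyl group on the quaternary carbon and a methallyl carbinol, which closes the trisubstituted cycloheptene (the last carbocycle formed).
3. The cyclopentane side chain ⇒ aldol coupling of the regiodefined dienolate of enone **7** with 3-methylbut-3-enal (**9**), then 1,4-reduction of the enone and isopropyl addition to the ketone to give the tertiary carbinol.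
4. The quaternary centre ⇒ Johnson–Claisen chirality transfer from (S)-3-methylcyclopent-2-en-1-ol (CBS reduction of **1**). Ring order: cyclopentane (already in **1**), then the side chain by aldol, then the cycloheptene by RCM.

*Assumptions (one line each):*
- The CBS catalyst enantiomer is chosen to give the (S)-alcohol.
- The aldol gives the desired trans/anti diastereomer as the major product (dr about 4:1), separable by chromatography.

## Steps

**Step 1**
Reactants: **1** 3-methylcyclopent-2-en-1-one
Product: **2** (S)-3-methylcyclopent-2-en-1-ol
Conditions: (R)-Me-CBS (10 mol%), BH3·SMe2, THF, −20 °C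
Reagents that add atoms: none
Why: The CBS (oxazaborolidine) reduction is catalyst-controlled 1,2-hydride delivery to one enone face and sets the carbinol (S), which is converted into the quaternary stereocentre in step 2.

**Step 2**
Reactants: **2**; **3** trimethyl orthoacetate
Product: **4** methyl (S)-2-(1-methylcyclopent-2-en-1-yl)acetate
Conditions: MeC(OMe)3 (3 equiv), EtCO2H (cat.), 140 °C, MeOH distilled off
Reagents that add atoms: trimethyl orthoacetate, CC(OC)(OC)OC (supplies CH2CO2Me)
Why: In the Johnson–Claisen [3,3] rearrangement the new C–C bond forms suprafacially on the face that carried the C–O bond, so the C1 stereocentre becomes the all-carbon quaternary stereocentre (C8a of the target).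

**Step 3**
Reactants: **4**
Product: **5** (S)-2-(1-methylcyclopent-2-en-1-yl)acetaldehyde
Conditions: DIBAL-H (1.1 equiv), toluene, −78 °C
Reagents that add atoms: none
Why: Partial ester reduction (DIBAL-H at −78 °C) stops at the aldehyde, and the quaternary centre is untouched.

**Step 4**
Reactants: **5**
Product: **6** (S)-3-allyl-3-methylcyclopent-1-ene
Conditions: Ph3P+CH3 Br−, KOt-Bu, THF, 0 °C → rt
Reagents that add atoms: methyltriphenylphosphonium bromide, C[P+](c1ccccc1)(c1ccccc1)c1ccccc1.[Br-] (adds =CH2)
Why: Wittig methylenation converts CH2CHO into the allyl group needed for RCM without creating any stereocentre.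

**Step 5**
Reactants: **6**
Product: **7** (R)-4-allyl-4-methylcyclopent-2-en-1-one (the descriptor changes only through CIP priorities)
Conditions: Pd(OH)2/C (20 mol%), t-BuOOH (5 equiv), K2CO3, CH2Cl2, rt
Reagents that add atoms: tert-butyl hydroperoxide, CC(C)(C)OO (supplies the carbonyl O)
Why: Allylic C–H oxidation is regiospecific because the ring alkene has only one allylic CH2 (C5, the future C3); the other allylic carbon is the quaternary centre.

**Step 6**
Reactants: **8** 3-methylbut-3-en-1-ol
Product: **9** 3-methylbut-3-enal
Conditions: Dess–Martin periodinane, NaHCO3, CH2Cl2, 0 °C; use crude immediately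
Reagents that add atoms: none
Why: A mild oxidation gives the aldehyde without isomerising it to the conjugated enal.

**Step 7**
Reactants: **10** 4-bromophenol
Product: **11** (4-bromophenoxy)-tert-butyldimethylsilane
Conditions: TBSCl, imidazole, DMF, rt
Reagents that add atoms: tert-butyldimethylsilyl chloride, CC(C)(C)[Si](C)(C)Cl
Why: Silyl protection of the phenol makes the aryl bromide compatible with organolithium chemistry.

**Step 8**
Reactants: **11**
Product: **12** 4-(tert-butyldimethylsilyloxy)benzoic acid
Conditions: n-BuLi, THF, −78 °C; then CO2 (s), −78 °C → rt; aq. HCl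
Reagents that add atoms: carbon dioxide, O=C=O (supplies the carboxyl carbon)
Why: Bromine–lithium exchange followed by carboxylation (aryllithium + CO2) builds the aryl acid fragment.

**Step 9 (aldol fragment coupling)**
Reactants: **7**; **9**
Product: **13** 4-allyl-4-methyl-5-[(1S?-configured, see SMILES) 1-(triethylsilyloxy)-3-methylbut-3-en-1-yl]cyclopent-2-en-1-one, with the side chain trans to the allyl group (cis to Me) and the carbinol anti
Conditions: LDA, THF, −78 °C; then **9**, −78 °C; then TESCl, −78 → 0 °C
Reagents that add atoms: triethylsilyl chloride, CC[Si](CC)(CC)Cl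
Why: In this aldol reaction only C5 of the enone can be deprotonated (C4 is quaternary), so the cross-conjugated dienolate is regiodefined. The aldehyde approaches anti to the larger allyl group, giving the trans ring relationship at C3a. The ring-constrained (E)-enolate reacts through a chair Zimmerman–Traxler transition state to give the anti carbinol, and O-silylation prevents retro-aldol and E1cB elimination.

**Step 10**
Reactants: **13**
Product: **14** saturated ketone (same stereocentres)
Conditions: [(Ph3P)CuH]6 (cat.), PhSiH3, toluene, 0 °C; aq. NH4Cl
Reagents that add atoms: none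
Why: Stryker-type Cu–H conjugate reduction reduces only the enone C=C (the terminal alkenes and the silyl ether are untouched) and creates no stereocentre.

**Step 11**
Reactants: **14**
Product: **15** tertiary alcohol (isopropyl carbinol)
Conditions: i-PrMgCl·LiCl, anhydrous CeCl3, THF, −78 → −20 °C
Reagents that add atoms: isopropylmagnesium chloride, CC(C)[Mg]Cl (supplies i-Pr)
Why: Organocerium addition suppresses enolisation and reduction of the hindered ketone. The nucleophile attacks anti to the adjacent bulky C3a side chain, which puts the OH cis to that chain and the i-Pr trans, as in the target.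

**Step 12**
Reactants: **15**
Product: **16** bicyclic 5-7 TES ether (trisubstituted cycloheptene)
Conditions: Hoveyda–Grubbs II (5 mol%), toluene (2 mM), 80 °C
Reagents that add atoms: none (ethylene is lost)
Why: Ring-closing metathesis joins the terminal allyl alkene and the 1,1-disubstituted methallyl alkene to form the trisubstituted C6=C7 alkene, and no stereocentre is touched.

**Step 13**
Reactants: **16**
Product: **17** jaeschkeanadiol (diol)
Conditions: HF·pyridine, pyridine/THF, 0 °C → rt
Reagents that add atoms: none
Why: Fluoride cleaves the secondary TES ether selectively; the free tertiary alcohol and the alkene are unaffected.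

**Step 14 (late fragment coupling)**
Reactants: **17**; **12**
Product: **18** jaeschkeanadiol 4-(TBSO)benzoate
Conditions: **12**, 2,4,6-Cl3C6H2COCl, Et3N, THF, rt; then **17**, DMAP, toluene, 50 °C
Reagents that add atoms: none
Why: Yamaguchi esterification through the mixed anhydride acylates only the secondary C4–OH (the tertiary OH is too hindered), with retention at that centre.

**Step 15**
Reactants: **18**
Product: **19** ferutinine
Conditions: TBAF/AcOH (1:1), THF, 0 °C
Reagents that add atoms: none
Why: Buffered fluoride removes the aryl TBS ether without cleaving or migrating the hindered ester.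

## Compound list
1 | 3-methylcyclopent-2-en-1-one | CC1=CC(=O)CC1 | starting material
2 | (S)-3-methylcyclopent-2-en-1-ol | O[C@@H]1C=C(C)CC1 | intermediate
3 | trimethyl orthoacetate | CC(OC)(OC)OC | starting material
4 | methyl (S)-2-(1-methylcyclopent-2-en-1-yl)acetate | COC(=O)C[C@@]1(C)C=CCC1 | intermediate
5 | (S)-2-(1-methylcyclopent-2-en-1-yl)acetaldehyde | O=CC[C@@]1(C)C=CCC1 | intermediate
6 | (S)-3-allyl-3-methylcyclopent-1-ene | C=CC[C@@]1(C)C=CCC1 | intermediate
7 | (R)-4-allyl-4-methylcyclopent-2-en-1-one | C=CC[C@@]1(C)C=CC(=O)C1 | intermediate
8 | 3-methylbut-3-en-1-ol | CC(=C)CCO | starting material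
9 | 3-methylbut-3-enal | CC(=C)CC=O | intermediate
10 | 4-bromophenol | Oc1ccc(Br)cc1 | starting material
11 | (4-bromophenoxy)-tert-butyldimethylsilane | CC(C)(C)[Si](C)(C)Oc1ccc(Br)cc1 | intermediate
12 | 4-(tert-butyldimethylsilyloxy)benzoic acid | CC(C)(C)[Si](C)(C)Oc1ccc(cc1)C(=O)O | intermediate
13 | aldol TES ether (enone) | C=CC[C@@]1(C)C=CC(=O)[C@@H]1[C@@H](O[Si](CC)(CC)CC)CC(C)=C | intermediate
14 | saturated ketone | C=CC[C@@]1(C)CCC(=O)[C@@H]1[C@@H](O[Si](CC)(CC)CC)CC(C)=C | intermediate
15 | isopropyl tertiary alcohol diene | C=CC[C@@]1(C)CC[C@@](O)(C(C)C)[C@@H]1[C@@H](O[Si](CC)(CC)CC)CC(C)=C | intermediate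
16 | bicyclic 5-7 TES ether | CC1=CC[C@@]2(C)CC[C@@](O)(C(C)C)[C@@H]2[C@@H](O[Si](CC)(CC)CC)C1 | intermediate
17 | jaeschkeanadiol | CC1=CC[C@@]2(C)CC[C@@](O)(C(C)C)[C@@H]2[C@@H](O)C1 | intermediate
18 | jaeschkeanadiol 4-(TBSO)benzoate | CC1=CC[C@@]2(C)CC[C@@](O)(C(C)C)[C@@H]2[C@@H](OC(=O)c2ccc(O[Si](C)(C)C(C)(C)C)cc2)C1 | intermediate
19 | ferutinine | CC1=CC[C@@]2(C)CC[C@@](O)(C(C)C)[C@@H]2[C@@H](OC(=O)c2ccc(O)cc2)C1 | target

## Totals
Total steps: 15. Longest linear sequence: 12 (steps 1–5, then 9–15). Branches: the aldehyde (1 step) and the aryl acid (2 steps) are prepared in parallel.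

## Three steps most likely to fail
1. **Step 9 (aldol):** the trans/anti diastereoselectivity is only moderate, and the aldehyde is prone to isomerisation and to proton transfer with the dienolate.
   Fallback: set C3a and C8a by conjugate addition of a vinyl cuprate to (R)-4-OTBS-2-methylcyclopentenone followed by trans-selective enolate allylation, then convert the vinyl group into the methallyl carbinol.
2. **Step 12 (RCM):** the trans-fused, trisubstituted cycloheptene may be too strained, or the reaction may oligomerise.
   Fallback: close the ring by intramolecular Nozaki–Hiyama–Kishi coupling of a vinyl iodide onto an aldehyde, followed by deoxygenation.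
3. **Step 5 (allylic oxidation):** oxidation may not be chemoselective in the presence of the terminal alkene, and the volatile hydrocarbon **6** is hard to handle.
   Fallback: oxidise at the ester stage (**4**, where no other alkene is present), protect the enone as a ketal, then convert the ester arm to the allyl group by DIBAL-H, Wittig methylenation and deketalisation.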